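Compound numbers are those of the steps below and are used throughout.

## Analysis of the target

The target 19 is a linear tridepside, the methyl ester of three 2,4-dihydroxy-6-methylbenzoic (orsellinic) acid units. Ring A is the terminal acyl unit with two free hydroxyls, ring B is the middle unit, and ring C carries the methyl ester. The rings are not fused: one aryl ester joins the carboxyl carbon of ring A to O4 of ring B, a second joins the carboxyl carbon of ring B to O4 of ring C. There is no stereocentre and no double-bond geometry to set. The sensitive groups are the two aryl esters, which are activated esters open to hydrolysis, alcoholysis and acyl migration, and the methyl ester, which must survive to the end. The difficulty lies in order and differentiation: three almost identical units must be joined head to tail, and ring B must engage its carboxyl and O4 while its O2–H stays free. Each ring has the oxygenation pattern of a folded tetraketide. On ring B, C1 bears the ester carbon, C2 and C4 bear oxygen and C6 bears methyl, so the ester carbon with C1–C3 is an acetoacetate fragment and C4–C6 with the methyl is an acetoacetyl fragment. The strategy uses this: ring B is grown on O4 of ring C from an aryl acetoacetate and appears already esterified at the right oxygen, with O4–H free and O2–H chelated.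

## Retrosynthetic reasoning

**19 from 18.** The three benzyl–oxygen bonds are cut last. Benzyl ethers are chosen because neutral hydrogenolysis leaves aryl esters and the methyl ester alone, whereas acidic or basic deprotection would endanger the depside bonds.

**18 from 14 and 16 (through 17).** The acyl carbon–O4 bond between ring A and ring B is cut. Ring A is only an acyl donor with both hydroxyls masked, and its dibenzyl ether acid 16 comes in two ordinary steps from 1. The forward acylation must choose O4–H of ring B over O2–H. The latter is hydrogen-bonded to the ring B ester carbonyl and flanked by it, and ring C offers no hydroxyl.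

**14 from 8 and 12.** This is the central disconnection: the C3–C4 and C1–C6 bonds of ring B are cut and the B–C ester is left intact. Cutting that ester instead would call for an orsellinic acid with free carboxyl, temporarily blocked O4 and separately handled O2. Taking the ring apart gives an acetoacetate of the ring C phenol, written as diene 8, and the three-carbon dielectrophile 12. Ring B then needs no protecting group at any stage. The forward reaction must form the C3–C4 bond first, close through carbon and not oxygen, and spare the aryl ester.

**8 from 7, and 7 from 4 and 5 (through 6).** The two silicon–oxygen bonds are cut, then the acetoacetyl–O4 bond. The acetoacetate is made under neutral conditions by trapping ketene 6, released thermally from 5, with the single free hydroxyl of 4.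

**4 from 3, 2 and 1.** The O2–benzyl and O4–allyl bonds are cut. Direct benzylation of 1 cannot be used, because alkylation goes to the unchelated, more acidic O4–H. O4 is therefore blocked first as an allyl ether (2), O2 is benzylated (3), and the allyl group is removed (4).

**12 from 11, 10 and 9.** The acid chloride goes back to the acid, the acid to its methyl ester, and the enol ether to the ketone of 9. The E enol ether fixes C6 at the ketone oxidation level with methoxy as the leaving group.

**16 from 15 and 1.** The methyl ester and the two benzyl ethers are cut, so ring A comes from the same starting material as ring C.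

## Alternatives that were turned down

**Alternative 1:** Ring A is cut at two exocyclic bonds, C6–CH3 and C1–carboxyl, and rebuilt on an aryne.
- Forward key step: halogen–magnesium exchange on 3,5-bis(benzyloxy)-2-iodophenyl 4-chlorobenzenesulfonate A1 and loss of the sulfonate would give 3,5-bis(benzyloxy)benzyne A2. A methylmagnesium halide would add at the aryne carbon remote from the neighbouring benzyloxy group. Carboxylation of the resulting arylmagnesium would give 2,4-bis(benzyloxy)-6-methylbenzoic acid A3.
- For it: the 1,2,3-substitution is set in one flask, the regiochemistry follows from inductive stabilisation of the carbanion next to the alkoxy group, and no ester linkage is present. On robustness of the key step it is stronger than the chosen strategy.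
- Against it: A3 is the same substance as 16, which the route reaches in two steps from 1. A1 needs a regioselective iodination between a hydroxyl and a benzyloxy group of a symmetrical precursor, which is longer than that. The exchange reagent can also add to A2.
- Comparison: it leaves the middle ring, the real problem, untouched. The chosen strategy puts its carbon–carbon bond formation on ring B, where it replaces protecting-group differentiation.

**Alternative 2:** Ring A is cut at C3–C4 and C5–C6 into a 2-pyranone and a two-carbon ketene equivalent.
- Forward key step: pyranone ester A4, a 4-(benzyloxy)-6-methyl-2-oxo-2H-pyran-5-carboxylate of the benzyl-protected ring B–ring C phenol, would add 1,1-bis(trimethylsilyloxy)ethene A5 across pyranone C3 and C6 in an inverse-demand [4+2] reaction. Decarboxylative cycloreversion and loss of one silyloxy group would give the tribenzyl ether A6.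
- For it: the polarisation is unambiguous, with the nucleophilic CH2 of A5 going to C6, beta to the ester. It is the most convergent plan, since the last carbon–carbon bond formation completes the skeleton; on this point it is stronger than the chosen strategy.
- Against it: A4 requires the ring B–ring C phenol with ring B already differentiated, which is the intermediate the chosen strategy avoids making by protecting-group chemistry, and a pyranone acid as well. Pyranone C6 bears methyl, so the cycloaddition creates a fully substituted bridgehead and is further slowed by donation from the ring oxygen. The heating this implies exposes two aryl esters to A5, a carbon nucleophile that can be C-acylated.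
- Comparison: it is longer, and it spends its key step on the ring that is easiest to source. The chosen strategy is less convergent but makes the ring that cannot be bought in a usable form.

**Alternative 3:** Ring C is cut into a four-carbon vinylketene (C2, C1, C6, C5) and a two-carbon alkyne (C3, C4) that carries the depside oxygen.
- Forward key step: irradiation of methyl (2E)-5-diazo-3-methyl-4-oxopent-2-enoate A7 would cause a Wolff rearrangement (C5–C6 bond) to a vinylketene. This would add the ethynyl ester A8 of the ring A–ring B acid in a [2+2] reaction (C2–C3 and C4–C5 bonds). Four-electron ring opening, six-electron closure (C1–C2 bond) and tautomerisation would give A9 with the C2 hydroxyl free.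
- For it: one step makes a fully substituted ring with the oxygen at C4 placed by the mechanism, ring C needs no protecting group, and A7 is small. On ring C protecting-group economy it is stronger than the chosen route, which spends three steps there.
- Against it: A8 is an alkynyl carboxylate, a very reactive acyl donor that is hard to make from a di-ortho-substituted acid. It is far less electron-rich than the silyloxy- and alkoxy-alkynes on which this benzannulation depends. Ultraviolet light on a substrate with two aryl esters invites photo-Fries rearrangement. The ring A–ring B acid again needs a differentiated ring B.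
- Comparison: it builds ring C, which is available as 1. The chosen strategy uses only thermal and Lewis acid steps and keeps ring B free of protecting groups.

Key step: step 9

## Route

Remarks on the chemistry:
- Ring positions are numbered from the carbonyl-bearing carbon (C1), with oxygen on C2 and C4 and methyl on C6.
- The C1=C2 double bond of diene 8 is drawn as Z. Either geometry would serve, because it disappears when ring B becomes aromatic.

Step 1
Reactants: 1 methyl orsellinate (methyl 2,4-dihydroxy-6-methylbenzoate)
Product: 2 methyl 2-hydroxy-6-methyl-4-(prop-2-en-1-yloxy)benzoate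
Conditions: allyl bromide (1.05 equiv), K2CO3, acetone, 56 °C
Reagents that add atoms: allyl bromide, C=CCBr
Why: Williamson etherification; O4–H is the more acidic, unchelated hydroxyl, while O2–H is held in a hydrogen bond to the ester carbonyl, so one equivalent of halide should alkylate O4 only.

Step 2
Reactants: 2 methyl 2-hydroxy-6-methyl-4-(prop-2-en-1-yloxy)benzoate
Product: 3 methyl 2-(benzyloxy)-6-methyl-4-(prop-2-en-1-yloxy)benzoate
Conditions: BnBr, K2CO3, DMF, 60 °C
Reagents that add atoms: benzyl bromide, BrCc1ccccc1
Why: Williamson etherification of the chelated phenol, which needs the dipolar solvent and warming; with O4 blocked the benzyl group can only go to O2.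

Step 3
Reactants: 3 methyl 2-(benzyloxy)-6-methyl-4-(prop-2-en-1-yloxy)benzoate
Product: 4 methyl 2-(benzyloxy)-4-hydroxy-6-methylbenzoate
Conditions: Pd(PPh3)4 (cat.), morpholine, THF, 20 °C
Reagents that add atoms: none
Why: Tsuji–Trost deallylation; zerovalent palladium ionises the aryl allyl ether to an allylpalladium complex and the phenoxide, morpholine takes up the allyl group, and the benzyl ether and methyl ester are inert.

Step 4
Reactants: 4 methyl 2-(benzyloxy)-4-hydroxy-6-methylbenzoate; 5 2,2,6-trimethyl-4H-1,3-dioxin-4-one
Product: 7 methyl 2-(benzyloxy)-6-methyl-4-[(3-oxobutanoyl)oxy]benzoate, via acetylketene 6 (not isolated)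
Conditions: toluene, 110 °C
Reagents that add atoms: none
Why: Acetoacetylation by acylketene trapping; 5 fragments by retro-[4+2] reaction to acetylketene, which adds the only free hydroxyl of 4 under neutral conditions.

Step 5
Reactants: 7 methyl 2-(benzyloxy)-6-methyl-4-[(3-oxobutanoyl)oxy]benzoate
Product: 8 methyl 2-(benzyloxy)-4-{[(1Z)-1,3-bis(trimethylsilyloxy)buta-1,3-dien-1-yl]oxy}-6-methylbenzoate
Conditions: TMSOTf (2.2 equiv), Et3N (3 equiv), Et2O, 0 → 20 °C; ammonium salt layer removed under argon, used crude
Reagents that add atoms: trimethylsilyl trifluoromethanesulfonate, C[Si](C)(C)OS(=O)(=O)C(F)(F)F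
Why: Soft enolisation to a 1,3-bis(silyloxy)-1,3-diene; the ketone enol is silylated first, then silylation of the ester carbonyl and loss of a terminal proton give the diene without a strong base that could expel the aryloxide by an E1cB path.

Step 6
Reactants: 9 methyl acetoacetate
Product: 10 methyl (2E)-3-methoxybut-2-enoate
Conditions: HC(OMe)3, cat. H2SO4, MeOH, 20 → 50 °C; distillation
Reagents that add atoms: trimethyl orthoformate, COC(OC)OC
Why: Acid-catalysed ketalisation with the orthoester and loss of methanol from the ketal; the conjugated E enol ether is the thermodynamic product.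

Step 7
Reactants: 10 methyl (2E)-3-methoxybut-2-enoate
Product: 11 (2E)-3-methoxybut-2-enoic acid
Conditions: KOH, H2O/MeOH, 60 °C; then cold 1 M HCl to pH 3
Reagents that add atoms: potassium hydroxide, [K+].[OH-]
Why: Saponification; the enol ether is a vinylogous carbonate that is stable to base, and brief cold acidification should precipitate the acid before the enol ether hydrolyses.

Step 8
Reactants: 11 (2E)-3-methoxybut-2-enoic acid
Product: 12 (2E)-3-methoxybut-2-enoyl chloride
Conditions: (COCl)2, cat. DMF, CH2Cl2, 0 → 20 °C; volatiles removed, used at once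
Reagents that add atoms: oxalyl chloride, O=C(Cl)C(Cl)=O
Why: Chlorination of the acid through the Vilsmeier-type chloroiminium species; the gaseous by-products leave, so the acid-sensitive enol ether is not held in acid.

Step 9
Reactants: 8 methyl 2-(benzyloxy)-4-{[(1Z)-1,3-bis(trimethylsilyloxy)buta-1,3-dien-1-yl]oxy}-6-methylbenzoate; 12 (2E)-3-methoxybut-2-enoyl chloride
Product: 14 methyl 2-(benzyloxy)-4-[(2,4-dihydroxy-6-methylbenzoyl)oxy]-6-methylbenzoate, via 7-methoxy-3,5-dioxooct-6-enoate ester 13 (not isolated)
Conditions: 8 (1.3 equiv), 12, TiCl4 (1.5 equiv), CH2Cl2, −78 → 0 °C; then cold 1 M HCl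
Reagents that add atoms: none
Why: TiCl4 activates acid chloride 12, and the terminal CH2 of diene 8, its most nucleophilic and least hindered carbon, attacks the acyl carbon with loss of chloride and one silyl group, forming the C3–C4 bond and giving 13 as its silyl or titanium enolate. Titanium on the new C4 carbonyl turns the methoxy enone into a vinylogous oxocarbenium ion, and the still enolised C1 adds to C6 in a Mukaiyama–Michael addition, forming the C1–C6 bond. Ring B closes in a 6-endo-trig mode, both carbons of the C5=C6 bond lying inside the new ring, and loss of the methoxy group from C6 followed by enolisation of the C4 ketone gives the arene. The closest known reaction type is the TiCl4-mediated Chan [3+3] cycloaromatisation of 1,3-bis(silyloxy)-1,3-dienes with masked 1,3-dicarbonyl electrophiles, here in the variant with a carboxyl-level electrophile that gives a resorcylate instead of a salicylate. No stereocentre is formed. The diene terminus must attack the acyl carbon before C6, since the reverse order would give the 2,6-dihydroxy-4-methyl isomer; the acyl chloride carbon is the more electrophilic and unhindered site, while C6 is fully substituted and deactivated by its methoxy donor until the acyl carbon has become a titanium-bound ketone. Carbon and not oxygen must close the ring; the oxygen on C2 stays capped by silicon or titanium, which leaves C1 as the nucleophilic terminus. The neutral diene, the absence of base and the low temperature should spare the aryl ester, the methyl ester and the benzyl ether of ring C.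

Step 10
Reactants: 1 methyl orsellinate
Product: 15 methyl 2,4-bis(benzyloxy)-6-methylbenzoate
Conditions: BnBr (2.5 equiv), K2CO3, DMF, 60 °C
Reagents that add atoms: benzyl bromide, BrCc1ccccc1
Why: Exhaustive Williamson etherification; excess halide and warming in DMF alkylate the chelated O2–H as well as O4–H.

Step 11
Reactants: 15 methyl 2,4-bis(benzyloxy)-6-methylbenzoate
Product: 16 2,4-bis(benzyloxy)-6-methylbenzoic acid
Conditions: KOH, DMSO/H2O, 90 °C; then 1 M HCl
Reagents that add atoms: potassium hydroxide, [K+].[OH-]
Why: Saponification of a di-ortho-substituted benzoate, which needs poorly solvated hydroxide and heat; benzyl aryl ethers are stable to these conditions.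

Step 12
Reactants: 16 2,4-bis(benzyloxy)-6-methylbenzoic acid; 14 methyl 2-(benzyloxy)-4-[(2,4-dihydroxy-6-methylbenzoyl)oxy]-6-methylbenzoate
Product: 18 methyl 2-(benzyloxy)-4-[(4-{[2,4-bis(benzyloxy)-6-methylbenzoyl]oxy}-2-hydroxy-6-methylbenzoyl)oxy]-6-methylbenzoate, via 2,4-bis(benzyloxy)-6-methylbenzoyl chloride 17 (not isolated)
Conditions: 16, (COCl)2, cat. DMF, CH2Cl2, 0 → 20 °C, evaporation; then 14, Et3N, cat. DMAP, CH2Cl2, 0 → 20 °C
Reagents that add atoms: none
Why: Acid chloride formation followed by DMAP-catalysed acyl transfer to a phenol; ring B O4–H is free and the more acidic hydroxyl, while ring B O2–H is chelated to and flanked by its ester carbonyl and ring C has no hydroxyl, so one equivalent of 17 should acylate O4 only.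

Step 13
Reactants: 18 methyl 2-(benzyloxy)-4-[(4-{[2,4-bis(benzyloxy)-6-methylbenzoyl]oxy}-2-hydroxy-6-methylbenzoyl)oxy]-6-methylbenzoate
Product: 19 methyl 4-[(4-{[2,4-dihydroxy-6-methylbenzoyl]oxy}-2-hydroxy-6-methylbenzoyl)oxy]-2-hydroxy-6-methylbenzoate (target)
Conditions: H2 (1 atm), 10% Pd/C, EtOAc/THF, 20 °C
Reagents that add atoms: none
Why: Catalytic hydrogenolysis of three benzyl aryl ethers; aryl esters and the methyl ester are inert, and the aprotic solvent excludes transesterification of the depside bonds.

## Compound list

1 | methyl orsellinate (methyl 2,4-dihydroxy-6-methylbenzoate) | COC(=O)c1c(C)cc(O)cc1O | starting material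
2 | methyl 2-hydroxy-6-methyl-4-(prop-2-en-1-yloxy)benzoate | COC(=O)c1c(C)cc(OCC=C)cc1O | intermediate
3 | methyl 2-(benzyloxy)-6-methyl-4-(prop-2-en-1-yloxy)benzoate | COC(=O)c1c(C)cc(OCC=C)cc1OCc1ccccc1 | intermediate
4 | methyl 2-(benzyloxy)-4-hydroxy-6-methylbenzoate | COC(=O)c1c(C)cc(O)cc1OCc1ccccc1 | intermediate
5 | 2,2,6-trimethyl-4H-1,3-dioxin-4-one | CC1=CC(=O)OC(C)(C)O1 | starting material
6 | acetylketene (but-1-ene-1,3-dione) | CC(=O)C=C=O | intermediate (not isolated)
7 | methyl 2-(benzyloxy)-6-methyl-4-[(3-oxobutanoyl)oxy]benzoate | COC(=O)c1c(C)cc(OC(=O)CC(C)=O)cc1OCc1ccccc1 | intermediate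
8 | methyl 2-(benzyloxy)-4-{[(1Z)-1,3-bis(trimethylsilyloxy)buta-1,3-dien-1-yl]oxy}-6-methylbenzoate | COC(=O)c1c(C)cc(O/C(O[Si](C)(C)C)=C/C(=C)O[Si](C)(C)C)cc1OCc1ccccc1 | intermediate
9 | methyl acetoacetate | COC(=O)CC(C)=O | starting material
10 | methyl (2E)-3-methoxybut-2-enoate | CO/C(C)=C/C(=O)OC | intermediate
11 | (2E)-3-methoxybut-2-enoic acid | CO/C(C)=C/C(=O)O | intermediate
12 | (2E)-3-methoxybut-2-enoyl chloride | CO/C(C)=C/C(Cl)=O | intermediate
13 | methyl 2-(benzyloxy)-4-{[(6E)-7-methoxy-3,5-dioxooct-6-enoyl]oxy}-6-methylbenzoate (present as its silyl or titanium enolate) | COC(=O)c1c(C)cc(OC(=O)CC(=O)CC(=O)/C=C(\C)OC)cc1OCc1ccccc1 | intermediate (not isolated)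
14 | methyl 2-(benzyloxy)-4-[(2,4-dihydroxy-6-methylbenzoyl)oxy]-6-methylbenzoate | COC(=O)c1c(C)cc(OC(=O)c2c(C)cc(O)cc2O)cc1OCc1ccccc1 | intermediate
15 | methyl 2,4-bis(benzyloxy)-6-methylbenzoate | COC(=O)c1c(C)cc(OCc2ccccc2)cc1OCc1ccccc1 | intermediate
16 | 2,4-bis(benzyloxy)-6-methylbenzoic acid | Cc1cc(OCc2ccccc2)cc(OCc2ccccc2)c1C(=O)O | intermediate
17 | 2,4-bis(benzyloxy)-6-methylbenzoyl chloride | Cc1cc(OCc2ccccc2)cc(OCc2ccccc2)c1C(Cl)=O | intermediate (not isolated)
18 | methyl 2-(benzyloxy)-4-[(4-{[2,4-bis(benzyloxy)-6-methylbenzoyl]oxy}-2-hydroxy-6-methylbenzoyl)oxy]-6-methylbenzoate | COC(=O)c1c(C)cc(OC(=O)c2c(C)cc(OC(=O)c3c(C)cc(OCc4ccccc4)cc3OCc3ccccc3)cc2O)cc1OCc1ccccc1 | intermediate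
19 | methyl 4-[(4-{[2,4-dihydroxy-6-methylbenzoyl]oxy}-2-hydroxy-6-methylbenzoyl)oxy]-2-hydroxy-6-methylbenzoate | COC(=O)c1c(C)cc(OC(=O)c2c(C)cc(OC(=O)c3c(C)cc(O)cc3O)cc2O)cc1O | target

## Step count and least certain steps

Total step count: 13. Longest linear sequence: 8 steps (steps 1, 2, 3, 4, 5, 9, 12, 13).

**Step 9 (key step).**
- What may go wrong: after the first bond has formed the chain may close through an enol oxygen to a pyranone, or lactonise with expulsion of the ring C aryloxide. The aryloxy group is a good leaving group and the enol oxygens sit at ring-forming distance. The diene may also hydrolyse before it reacts, and TiCl4 may cleave the ring C benzyl ether with chelation assistance from the neighbouring ester.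
- Fallback: ring B is brought in as a preformed, differentiated orsellinate by conventional depside assembly. It sets out from 3 and 4 (with 16) and rejoins the route at 19.
- Saponification of 3 (KOH, DMSO/H2O, 90 °C) gives 2-(benzyloxy)-6-methyl-4-(prop-2-en-1-yloxy)benzoic acid F1.
- Oxalyl chloride with catalytic DMF converts F1 into 2-(benzyloxy)-6-methyl-4-(prop-2-en-1-yloxy)benzoyl chloride F2.
- F2 acylates 4 (Et3N, cat. DMAP, CH2Cl2) to give methyl 2-(benzyloxy)-4-{[2-(benzyloxy)-6-methyl-4-(prop-2-en-1-yloxy)benzoyl]oxy}-6-methylbenzoate F3.
- Deallylation with Pd(PPh3)4 and morpholine frees O4 of ring B in methyl 2-(benzyloxy)-4-{[2-(benzyloxy)-4-hydroxy-6-methylbenzoyl]oxy}-6-methylbenzoate F4.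
- Acylation of F4 with 17, made from 16 as in step 12, gives methyl 2-(benzyloxy)-4-[(2-(benzyloxy)-4-{[2,4-bis(benzyloxy)-6-methylbenzoyl]oxy}-6-methylbenzoyl)oxy]-6-methylbenzoate F5.
- Hydrogenolysis of F5 over Pd/C gives 19.

**Step 5.**
- What may go wrong: the second silylation may stall, the aryl acetoacetate may fragment to a ketene and the phenoxide, or the diene may hydrolyse during handling. An aryl ester enolate has a better leaving group than the alkyl esters on which such dienes are usually made.
- Fallback: the triketide chain is built on the dioxinone instead of on a silyl diene. It sets out from 5, 12 and 4 and rejoins at 14 by way of 13.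
- The lithium dienolate of 5 (LiHMDS, THF, −78 °C, two equivalents) is acylated at its exocyclic carbon by 12 to give 6-[(3E)-4-methoxy-2-oxopent-3-en-1-yl]-2,2-dimethyl-4H-1,3-dioxin-4-one F6.
- Heating F6 with 4 in toluene at 110 °C releases the acylketene (6E)-7-methoxyocta-1,6-diene-1,3,5-trione F7, which 4 traps to give 13.
- TiCl4 in CH2Cl2 then closes 13 to 14 as in step 9.

**Step 12.**
- What may go wrong: the di-ortho-substituted acid chloride may react slowly, and the base with DMAP may then cause acyl migration between phenolic oxygens or acylation of the chelated hydroxyl.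
- Fallback: the coupling is run under acid with no phenoxide present. It sets out from 16 and 14 and rejoins at 18.
- Trifluoroacetic anhydride in toluene at 20 °C converts 16 into 2,4-bis(benzyloxy)-6-methylbenzoic trifluoroacetic anhydride F8. Its acylium character is stabilised by the two alkoxy groups, and it should transfer the aroyl group to the free O4–H of 14.

**Step 11.**
- What may go wrong: hydroxide may attack the carbonyl carbon too slowly, because it is shielded by the ortho methyl and ortho benzyloxy groups.
- Fallback: the ester is cleaved at the methyl carbon instead of the carbonyl carbon (no new compound, F0). It sets out from 15 and rejoins at 16.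
- Lithium propane-1-thiolate in DMF at 25–60 °C displaces the carboxylate from the O-methyl group by an SN2 reaction, and dilute HCl then liberates 16. The benzyl ethers should survive at this temperature.

## Further compounds

F1 | step 9 | 2-(benzyloxy)-6-methyl-4-(prop-2-en-1-yloxy)benzoic acid | Cc1cc(OCC=C)cc(OCc2ccccc2)c1C(=O)O
F2 | step 9 | 2-(benzyloxy)-6-methyl-4-(prop-2-en-1-yloxy)benzoyl chloride | Cc1cc(OCC=C)cc(OCc2ccccc2)c1C(Cl)=O
F3 | step 9 | methyl 2-(benzyloxy)-4-{[2-(benzyloxy)-6-methyl-4-(prop-2-en-1-yloxy)benzoyl]oxy}-6-methylbenzoate | COC(=O)c1c(C)cc(OC(=O)c2c(C)cc(OCC=C)cc2OCc2ccccc2)cc1OCc1ccccc1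
F4 | step 9 | methyl 2-(benzyloxy)-4-{[2-(benzyloxy)-4-hydroxy-6-methylbenzoyl]oxy}-6-methylbenzoate | COC(=O)c1c(C)cc(OC(=O)c2c(C)cc(O)cc2OCc2ccccc2)cc1OCc1ccccc1
F5 | step 9 | methyl 2-(benzyloxy)-4-[(2-(benzyloxy)-4-{[2,4-bis(benzyloxy)-6-methylbenzoyl]oxy}-6-methylbenzoyl)oxy]-6-methylbenzoate | COC(=O)c1c(C)cc(OC(=O)c2c(C)cc(OC(=O)c3c(C)cc(OCc4ccccc4)cc3OCc3ccccc3)cc2OCc2ccccc2)cc1OCc1ccccc1
F6 | step 5 | 6-[(3E)-4-methoxy-2-oxopent-3-en-1-yl]-2,2-dimethyl-4H-1,3-dioxin-4-one | CO/C(C)=C/C(=O)CC1=CC(=O)OC(C)(C)O1
F7 | step 5 | (6E)-7-methoxyocta-1,6-diene-1,3,5-trione | CO/C(C)=C/C(=O)CC(=O)C=C=O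
F8 | step 12 | 2,4-bis(benzyloxy)-6-methylbenzoic trifluoroacetic anhydride | Cc1cc(OCc2ccccc2)cc(OCc2ccccc2)c1C(=O)OC(=O)C(F)(F)F
F0 | step 11 | none | none
A1 | alternative 1 | 3,5-bis(benzyloxy)-2-iodophenyl 4-chlorobenzenesulfonate | Clc1ccc(cc1)S(=O)(=O)Oc1cc(OCc2ccccc2)cc(OCc2ccccc2)c1I
A2 | alternative 1 | 3,5-bis(benzyloxy)benzyne | C1#CC(OCc2ccccc2)=CC(OCc2ccccc2)=C1
A3 | alternative 1 | 2,4-bis(benzyloxy)-6-methylbenzoic acid | Cc1cc(OCc2ccccc2)cc(OCc2ccccc2)c1C(=O)O
A4 | alternative 2 | methyl 2-(benzyloxy)-4-{[2-(benzyloxy)-4-({[4-(benzyloxy)-6-methyl-2-oxo-2H-pyran-5-yl]carbonyl}oxy)-6-methylbenzoyl]oxy}-6-methylbenzoate | COC(=O)c1c(C)cc(OC(=O)c2c(C)cc(OC(=O)C3=C(C)OC(=O)C=C3OCc3ccccc3)cc2OCc2ccccc2)cc1OCc1ccccc1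
A5 | alternative 2 | 1,1-bis(trimethylsilyloxy)ethene | C=C(O[Si](C)(C)C)O[Si](C)(C)C
A6 | alternative 2 | methyl 2-(benzyloxy)-4-[(2-(benzyloxy)-4-{[2-(benzyloxy)-4-hydroxy-6-methylbenzoyl]oxy}-6-methylbenzoyl)oxy]-6-methylbenzoate | COC(=O)c1c(C)cc(OC(=O)c2c(C)cc(OC(=O)c3c(C)cc(O)cc3OCc3ccccc3)cc2OCc2ccccc2)cc1OCc1ccccc1
A7 | alternative 3 | methyl (2E)-5-diazo-3-methyl-4-oxopent-2-enoate | COC(=O)/C=C(\C)C(=O)C=[N+]=[N-]
A8 | alternative 3 | ethynyl 2-(benzyloxy)-4-{[2,4-bis(benzyloxy)-6-methylbenzoyl]oxy}-6-methylbenzoate | C#COC(=O)c1c(C)cc(OC(=O)c2c(C)cc(OCc3ccccc3)cc2OCc2ccccc2)cc1OCc1ccccc1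
A9 | alternative 3 | methyl 4-[(2-(benzyloxy)-4-{[2,4-bis(benzyloxy)-6-methylbenzoyl]oxy}-6-methylbenzoyl)oxy]-2-hydroxy-6-methylbenzoate | COC(=O)c1c(C)cc(OC(=O)c2c(C)cc(OC(=O)c3c(C)cc(OCc4ccccc4)cc3OCc3ccccc3)cc2OCc2ccccc2)cc1O
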